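The two bonds that tie ring A to the dihydrofuran ring, O1–C7a and C3–C3a, are cut together. The O1–C2–C3 unit that remains is the oxirane of a stilbene, and ring A is a 3-methoxyaryne whose electrophilic carbon (remote from OMe, future C7a) and latent nucleophilic carbon (ortho to OMe, future C3a) match that unit. One operation inserts the aryne into the epoxide C3–O bond: it forms both bonds, closes the furan ring and sets C3 trans to C2, whose configuration comes from a Shi epoxidation. The precursors are an ortho-silylaryl triflate carrying the C6 carbon as a methyl ester and the (2R,3R)-epoxide of pterostilbene triflate, the triflate steering C–O cleavage.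

Key step: step 5

Remark: the D-fructose-derived Shi ketone is assumed to show with 2 the facial preference it shows with trans-stilbene, which leads to the (R,R)-epoxide.

Step 1
Reactants: 1 pterostilbene, (E)-4-[2-(3,5-dimethoxyphenyl)ethenyl]phenol
Product: 2 (E)-4-[2-(3,5-dimethoxyphenyl)ethenyl]phenyl trifluoromethanesulfonate
Conditions: Tf2O, pyridine, CH2Cl2, 0 °C
Reagents that add atoms: trifluoromethanesulfonic anhydride, O=S(=O)(OS(=O)(=O)C(F)(F)F)C(F)(F)F
Why: O-Sulfonylation of the phenol (aryl triflate formation) is fast and chemoselective at 0 °C, and the triflate serves as phenol protecting group and as the electron-withdrawing handle needed in steps 2, 5 and 8.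

Step 2
Reactants: 2 (E)-4-[2-(3,5-dimethoxyphenyl)ethenyl]phenyl trifluoromethanesulfonate
Product: 3 4-[(2R,3R)-3-(3,5-dimethoxyphenyl)oxiran-2-yl]phenyl trifluoromethanesulfonate
Conditions: D-fructose-derived Shi ketone (30 mol %), Oxone, K2CO3, n-Bu4NHSO4 (cat.), MeCN–dimethoxymethane, aq. Na2B4O7–EDTA buffer, 0 °C
Reagents that add atoms: potassium peroxymonosulfate (active component of Oxone), [K+].[O-]S(=O)(=O)OO
Why: Shi asymmetric epoxidation: the chiral dioxirane generated from the D-fructose-derived ketone and Oxone delivers oxygen through a spiro transition state to one face of the trans-disubstituted alkene, setting both epoxide carbons as R (the sense known for trans-stilbene), and the electron-poor triflyloxyphenyl ring keeps the product from ionising under the buffered conditions.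

Step 3
Reactants: 4 methyl 4-bromo-3,5-dihydroxybenzoate
Product: 5 methyl 4-bromo-3-hydroxy-5-methoxybenzoate
Conditions: MeI (1.0 equiv), K2CO3 (1.0 equiv), DMF, rt
Reagents that add atoms: iodomethane, CI
Why: Williamson ether synthesis with one equivalent of iodomethane desymmetrises the diol statistically, the monoether being separated by chromatography from the dimethyl ether and from unreacted 4, which is recycled.

Step 4
Reactants: 5 methyl 4-bromo-3-hydroxy-5-methoxybenzoate
Product: 8 methyl 3-methoxy-5-(trifluoromethanesulfonyloxy)-4-(trimethylsilyl)benzoate, via aryl trimethylsilyl ether 6 (not isolated), via lithium silylphenolate 7 (not isolated)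
Conditions: (Me3Si)2NH, THF, 70 °C, then evaporate; n-BuLi, THF, −100 °C; Tf2O, −100 °C → rt
Reagents that add atoms: hexamethyldisilazane, C[Si](C)(C)N[Si](C)(C)C; trifluoromethanesulfonic anhydride, O=S(=O)(OS(=O)(=O)C(F)(F)F)C(F)(F)F; n-butyllithium, [Li]CCCC (lithium of intermediate 7 only)
Why: Silylation of the phenol, then bromine–lithium exchange at −100 °C, which outruns addition of butyllithium to the methyl ester, gives an aryllithium flanked by OSiMe3 and OMe that undergoes immediate 1,3 O→C silyl migration (retro-Brook rearrangement) to phenolate 7, and O-triflation of 7 completes the Kobayashi-type aryne precursor in one pot.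

Step 5
Reactants: 3 4-[(2R,3R)-3-(3,5-dimethoxyphenyl)oxiran-2-yl]phenyl trifluoromethanesulfonate (2 equiv, excess recovered); 8 methyl 3-methoxy-5-(trifluoromethanesulfonyloxy)-4-(trimethylsilyl)benzoate
Product: 10 methyl (2S,3S)-3-(3,5-dimethoxyphenyl)-4-methoxy-2-[4-(trifluoromethanesulfonyloxy)phenyl]-2,3-dihydro-1-benzofuran-6-carboxylate, via 3-methoxyaryne 9 (not isolated)
Conditions: CsF (3 equiv), toluene–MeCN (3:1), rt → 40 °C, slow addition of 8 to 3
Reagents that add atoms: none
Why: Proposed new method: fluoride removes the silyl group of 8 and expels triflate to give aryne 9, the epoxide oxygen of 3 adds to the aryne carbon remote from methoxy (O1–C7a) so that the aryl anion sits ortho to methoxy, and the strained aryloxiranium then ionises at the 3,5-dimethoxyphenyl-bearing carbon, whose cation is captured by the aryl anion (C3–C3a). The closest known reaction type is the insertion of arynes into the benzylic C–O bond of monoaryl epoxides such as styrene oxide, besides aryne σ-insertions in general; a trans-stilbene oxide with two differentiated aryl groups has not served as substrate. The dihydrofuran ring closes by collapse of the aryl anion onto the benzylic cation inside the zwitterion, formally a 5-endo-tet substitution that becomes feasible because C–O heterolysis precedes C–C bond formation. C2 keeps its four ligands and hence the configuration fixed in step 2, and the new stereocentre C3 is set by substrate control from C2: the planar cation is captured on the face vacated by oxygen, which puts the 3,5-dimethoxyphenyl group trans to the C2 aryl group, the arrangement already present in the trans epoxide and the less strained one in the product. Two regioselectivities are needed: that of the aryne addition, secured by the inductive polarisation of 9 by its 3-methoxy group, and that of the C–O cleavage, secured by the para-triflyloxy group of 3, a strong σ-acceptor and poor π-donor that destabilises positive charge at its own benzylic carbon much more than two meta-methoxy groups do at the other. Excess epoxide, slow release of 9 and a toluene-rich medium are meant to suppress aryne self-reaction, protonation of the aryl anion by acetonitrile and three-component trapping of the oxiranium ion.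

Step 6
Reactants: 10 methyl (2S,3S)-3-(3,5-dimethoxyphenyl)-4-methoxy-2-[4-(trifluoromethanesulfonyloxy)phenyl]-2,3-dihydro-1-benzofuran-6-carboxylate
Product: 11 4-[(2S,3S)-3-(3,5-dimethoxyphenyl)-6-(hydroxymethyl)-4-methoxy-2,3-dihydro-1-benzofuran-2-yl]phenyl trifluoromethanesulfonate
Conditions: DIBAL-H (2.5 equiv), CH2Cl2, −78 → 0 °C; aq. Rochelle salt
Reagents that add atoms: none
Why: Ester reduction with DIBAL-H proceeds through the aldehyde to the primary benzylic alcohol at low temperature, where the aryl triflate, the aryl methyl ethers and the benzylic ring ether are inert and neither stereocentre is involved.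

Step 7
Reactants: 11 4-[(2S,3S)-3-(3,5-dimethoxyphenyl)-6-(hydroxymethyl)-4-methoxy-2,3-dihydro-1-benzofuran-2-yl]phenyl trifluoromethanesulfonate
Product: 12 4-[(2S,3S)-3-(3,5-dimethoxyphenyl)-6-formyl-4-methoxy-2,3-dihydro-1-benzofuran-2-yl]phenyl trifluoromethanesulfonate
Conditions: activated MnO2 (excess), CH2Cl2, rt
Reagents that add atoms: none
Why: Activated manganese dioxide oxidises benzylic alcohols selectively to aldehydes without over-oxidation and does not touch the triflate, the ethers or the C2 and C3 stereocentres.

Step 8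
Reactants: 12 4-[(2S,3S)-3-(3,5-dimethoxyphenyl)-6-formyl-4-methoxy-2,3-dihydro-1-benzofuran-2-yl]phenyl trifluoromethanesulfonate
Product: 13 4-[(2S,3S)-3-(3,5-dihydroxyphenyl)-6-formyl-4-hydroxy-2,3-dihydro-1-benzofuran-2-yl]phenyl trifluoromethanesulfonate
Conditions: BBr3 (excess), CH2Cl2, −78 → 0 °C; then H2O
Reagents that add atoms: none
Why: Boron tribromide ether cleavage (complexation at oxygen, then bromide attack at methyl) removes the three methyl ethers while the aryl triflate is inert and, as an acceptor para to C2, disfavours Lewis-acid ionisation of the benzylic C2–O1 bond, so that the ring and both stereocentres should survive; the formyl group is released from its boron complex on aqueous quench.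

Step 9
Reactants: 13 4-[(2S,3S)-3-(3,5-dihydroxyphenyl)-6-formyl-4-hydroxy-2,3-dihydro-1-benzofuran-2-yl]phenyl trifluoromethanesulfonate
Product: 14 (2S,3S)-3-(3,5-dihydroxyphenyl)-4-hydroxy-2-(4-hydroxyphenyl)-2,3-dihydro-1-benzofuran-6-carbaldehyde
Conditions: Et4NOH (35 % aq., 6 equiv), degassed 1,4-dioxane, rt, Ar; then 1 M HCl to pH 4
Reagents that add atoms: none
Why: Hydroxide attacks the sulfur of the aryl triflate (sulfonate ester hydrolysis, S–O cleavage) and frees the phenolate without breaking any C–O bond, and at room temperature under argon the polyphenolate should neither oxidise nor open at C2, so acidification gives the target with both stereocentres unchanged.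

Compound list
1 | pterostilbene, (E)-4-[2-(3,5-dimethoxyphenyl)ethenyl]phenol | COc1cc(/C=C/c2ccc(O)cc2)cc(OC)c1 | starting material
2 | (E)-4-[2-(3,5-dimethoxyphenyl)ethenyl]phenyl trifluoromethanesulfonate | COc1cc(/C=C/c2ccc(OS(=O)(=O)C(F)(F)F)cc2)cc(OC)c1 | intermediate
3 | 4-[(2R,3R)-3-(3,5-dimethoxyphenyl)oxiran-2-yl]phenyl trifluoromethanesulfonate | O1[C@H](c2ccc(OS(=O)(=O)C(F)(F)F)cc2)[C@H]1c1cc(OC)cc(OC)c1 | intermediate
4 | methyl 4-bromo-3,5-dihydroxybenzoate | COC(=O)c1cc(O)c(Br)c(O)c1 | starting material
5 | methyl 4-bromo-3-hydroxy-5-methoxybenzoate | COC(=O)c1cc(O)c(Br)c(OC)c1 | intermediate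
6 | methyl 4-bromo-3-methoxy-5-(trimethylsilyloxy)benzoate | COC(=O)c1cc(O[Si](C)(C)C)c(Br)c(OC)c1 | intermediate
7 | lithium 3-methoxy-5-(methoxycarbonyl)-2-(trimethylsilyl)phenolate | [Li+].[O-]c1cc(C(=O)OC)cc(OC)c1[Si](C)(C)C | intermediate
8 | methyl 3-methoxy-5-(trifluoromethanesulfonyloxy)-4-(trimethylsilyl)benzoate | COC(=O)c1cc(OC)c([Si](C)(C)C)c(OS(=O)(=O)C(F)(F)F)c1 | intermediate
9 | methyl 3-methoxy-4,5-didehydrobenzoate (3-methoxyaryne) | COC(=O)C1=CC#CC(OC)=C1 | intermediate
10 | methyl (2S,3S)-3-(3,5-dimethoxyphenyl)-4-methoxy-2-[4-(trifluoromethanesulfonyloxy)phenyl]-2,3-dihydro-1-benzofuran-6-carboxylate | COC(=O)c1cc(OC)c2c(c1)O[C@H](c1ccc(OS(=O)(=O)C(F)(F)F)cc1)[C@H]2c1cc(OC)cc(OC)c1 | intermediate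
11 | 4-[(2S,3S)-3-(3,5-dimethoxyphenyl)-6-(hydroxymethyl)-4-methoxy-2,3-dihydro-1-benzofuran-2-yl]phenyl trifluoromethanesulfonate | OCc1cc(OC)c2c(c1)O[C@H](c1ccc(OS(=O)(=O)C(F)(F)F)cc1)[C@H]2c1cc(OC)cc(OC)c1 | intermediate
12 | 4-[(2S,3S)-3-(3,5-dimethoxyphenyl)-6-formyl-4-methoxy-2,3-dihydro-1-benzofuran-2-yl]phenyl trifluoromethanesulfonate | O=Cc1cc(OC)c2c(c1)O[C@H](c1ccc(OS(=O)(=O)C(F)(F)F)cc1)[C@H]2c1cc(OC)cc(OC)c1 | intermediate
13 | 4-[(2S,3S)-3-(3,5-dihydroxyphenyl)-6-formyl-4-hydroxy-2,3-dihydro-1-benzofuran-2-yl]phenyl trifluoromethanesulfonate | O=Cc1cc(O)c2c(c1)O[C@H](c1ccc(OS(=O)(=O)C(F)(F)F)cc1)[C@H]2c1cc(O)cc(O)c1 | intermediate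
14 | (2S,3S)-3-(3,5-dihydroxyphenyl)-4-hydroxy-2-(4-hydroxyphenyl)-2,3-dihydro-1-benzofuran-6-carbaldehyde | O=Cc1cc(O)c2c(c1)O[C@H](c1ccc(O)cc1)[C@H]2c1cc(O)cc(O)c1 | target

Total step count: 9.
Longest linear sequence: 7 steps (steps 1, 2, 5, 6, 7, 8, 9; the branch through steps 3 and 4 is equally long).

Steps most likely to fail

Step 5. The zwitterion may be diverted before the C–C bond forms: the aryl anion may be protonated, the benzylic cation may undergo a hydride shift, or ionisation may occur at the wrong benzylic carbon. The weakly nucleophilic epoxide oxygen may also capture the aryne inefficiently. The fallback forms C3–C3a and O1–C2 one after the other by known reactions; because both carbons are inverted on the way, it needs the mirror-image epoxide. It sets out from 2 and 5 and comes back to the route at 10. Stilbene 2 would be epoxidised with the enantiomeric Shi ketone (made from L-sorbose) under the conditions of step 2 to give 4-[(2S,3S)-3-(3,5-dimethoxyphenyl)oxiran-2-yl]phenyl trifluoromethanesulfonate F1. Phenol 5 would be protected with MOMCl and i-Pr2NEt as methyl 4-bromo-3-methoxy-5-(methoxymethoxy)benzoate F2. Bromine–magnesium exchange with i-PrMgCl·LiCl in THF at −20 °C, which tolerates the ester, would give methyl 4-(chloromagnesio)-3-methoxy-5-(methoxymethoxy)benzoate F3. Copper-catalysed (CuI, 10 mol %) SN2 opening of F1 by F3 is expected mainly at the carbon bearing the 3,5-dimethoxyphenyl group, with inversion, and should give methyl 4-[(1S,2R)-1-(3,5-dimethoxyphenyl)-2-hydroxy-2-[4-(trifluoromethanesulfonyloxy)phenyl]ethyl]-3-methoxy-5-(methoxymethoxy)benzoate F4; any regioisomer would be removed by chromatography. Removal of the MOM group with HCl in methanol would free methyl 4-[(1S,2R)-1-(3,5-dimethoxyphenyl)-2-hydroxy-2-[4-(trifluoromethanesulfonyloxy)phenyl]ethyl]-3-hydroxy-5-methoxybenzoate F5. Intramolecular Mitsunobu etherification (PPh3, DIAD, THF) would then close the ring with inversion at the carbinol carbon, which the para-triflyloxy group keeps on the SN2 path, to give 10.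

Step 4. Addition of butyllithium or of the aryllithium to the methyl ester may compete with bromine–lithium exchange and silyl migration, or the hindered phenolate may be triflated incompletely. The fallback makes the C–Si bond by cross-coupling and not by an organolithium; it sets out from 5 and comes back at 8. Benzylation (BnBr, K2CO3, DMF) would give methyl 3-(benzyloxy)-4-bromo-5-methoxybenzoate F6. Palladium-catalysed silylation with hexamethyldisilane (Pd2(dba)3, a di-tert-butylbiarylphosphine, KF, H2O, DMPU, 100 °C) would give methyl 3-(benzyloxy)-5-methoxy-4-(trimethylsilyl)benzoate F7. Hydrogenolysis (H2, Pd/C, EtOAc) would give methyl 3-hydroxy-5-methoxy-4-(trimethylsilyl)benzoate F8, and triflation with Tf2O and pyridine in CH2Cl2 at 0 °C would give 8.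

Step 8. The boron halide may attack the formyl group (conversion into a benzal bromide or Lewis-acid-induced degradation), or cleavage of the hindered C4 methyl ether may stall under conditions the aldehyde tolerates. The fallback demethylates before an aldehyde exists; it sets out from 10 and comes back at 13. Treatment of 10 with BBr3 in CH2Cl2 (−78 → 0 °C, methanol quench) would give methyl (2S,3S)-3-(3,5-dihydroxyphenyl)-4-hydroxy-2-[4-(trifluoromethanesulfonyloxy)phenyl]-2,3-dihydro-1-benzofuran-6-carboxylate F9. Reduction with excess DIBAL-H (the three phenols are deprotonated first) would give 4-[(2S,3S)-3-(3,5-dihydroxyphenyl)-4-hydroxy-6-(hydroxymethyl)-2,3-dihydro-1-benzofuran-2-yl]phenyl trifluoromethanesulfonate F10. Selective benzylic oxidation with activated MnO2 would give 13.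

Further compounds
F1 | step 5 | 4-[(2S,3S)-3-(3,5-dimethoxyphenyl)oxiran-2-yl]phenyl trifluoromethanesulfonate | O1[C@@H](c2ccc(OS(=O)(=O)C(F)(F)F)cc2)[C@@H]1c1cc(OC)cc(OC)c1
F2 | step 5 | methyl 4-bromo-3-methoxy-5-(methoxymethoxy)benzoate | COCOc1cc(C(=O)OC)cc(OC)c1Br
F3 | step 5 | methyl 4-(chloromagnesio)-3-methoxy-5-(methoxymethoxy)benzoate | COCOc1cc(C(=O)OC)cc(OC)c1[Mg]Cl
F4 | step 5 | methyl 4-[(1S,2R)-1-(3,5-dimethoxyphenyl)-2-hydroxy-2-[4-(trifluoromethanesulfonyloxy)phenyl]ethyl]-3-methoxy-5-(methoxymethoxy)benzoate | O[C@@H](c1ccc(OS(=O)(=O)C(F)(F)F)cc1)[C@H](c1c(OCOC)cc(C(=O)OC)cc1OC)c1cc(OC)cc(OC)c1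
F5 | step 5 | methyl 4-[(1S,2R)-1-(3,5-dimethoxyphenyl)-2-hydroxy-2-[4-(trifluoromethanesulfonyloxy)phenyl]ethyl]-3-hydroxy-5-methoxybenzoate | O[C@@H](c1ccc(OS(=O)(=O)C(F)(F)F)cc1)[C@H](c1c(O)cc(C(=O)OC)cc1OC)c1cc(OC)cc(OC)c1
F6 | step 4 | methyl 3-(benzyloxy)-4-bromo-5-methoxybenzoate | COC(=O)c1cc(OC)c(Br)c(OCc2ccccc2)c1
F7 | step 4 | methyl 3-(benzyloxy)-5-methoxy-4-(trimethylsilyl)benzoate | COC(=O)c1cc(OC)c([Si](C)(C)C)c(OCc2ccccc2)c1
F8 | step 4 | methyl 3-hydroxy-5-methoxy-4-(trimethylsilyl)benzoate | COC(=O)c1cc(OC)c([Si](C)(C)C)c(O)c1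
F9 | step 8 | methyl (2S,3S)-3-(3,5-dihydroxyphenyl)-4-hydroxy-2-[4-(trifluoromethanesulfonyloxy)phenyl]-2,3-dihydro-1-benzofuran-6-carboxylate | COC(=O)c1cc(O)c2c(c1)O[C@H](c1ccc(OS(=O)(=O)C(F)(F)F)cc1)[C@H]2c1cc(O)cc(O)c1
F10 | step 8 | 4-[(2S,3S)-3-(3,5-dihydroxyphenyl)-4-hydroxy-6-(hydroxymethyl)-2,3-dihydro-1-benzofuran-2-yl]phenyl trifluoromethanesulfonate | OCc1cc(O)c2c(c1)O[C@H](c1ccc(OS(=O)(=O)C(F)(F)F)cc1)[C@H]2c1cc(O)cc(O)c1
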